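The formyl-bearing dihydrobenzofuran (O1, C2, C3, C3a–C7a; the second dihydrobenzofuran carries primed numbers) is cut at O1–C7a and C2–C3. This leaves a 4-oxygenated benzaldehyde and a diarylmethane. Two features are exploited. C7a of the benzo ring lies para to the C5 formyl carbon (carried as a nitrile), so a C7a–F bond is open to SNAr. C3 is doubly benzylic and therefore acidic. In one operation the C3 carbanion adds to the aldehyde and the alkoxide displaces fluoride, which closes the dihydrofuran ring and sets C2 and C3 under control of the enantiopure primed unit. The precursor is a 3-(arylmethyl)-4-fluorobenzonitrile whose aryl group comes from an asymmetric rhodium carbene C–H insertion.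

Key step: step 9

Assumption: Rh2(PTAD)4 (PTAD = (1-adamantyl)(N-phthalimido)acetate) is taken as the enantiomer that delivers the (3'R) centre. Both enantiomers are equally available.

Remark: TIPS = triisopropylsilyl.

Step 1
Reactants: 1 1-bromo-3,5-dimethoxybenzene; 2 3,5-dimethoxybenzoyl chloride
Product: 4 (2-bromo-6-hydroxy-4-methoxyphenyl)(3,5-dimethoxyphenyl)methanone, via tetramethoxy ketone 3 (not isolated)
Conditions: AlCl3 (3 equiv), CH2Cl2, 0 °C to reflux; ice-water
Reagents that add atoms: none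
Why: Friedel–Crafts acylation should take place at C2 of 1 (para to one methoxy group, less crowded than the site between both), and the excess AlCl3 should then cleave only the methoxy group ortho to the new carbonyl group through a six-membered aluminium chelate (chelation-directed aryl methyl ether cleavage).

Step 2
Reactants: 4 (2-bromo-6-hydroxy-4-methoxyphenyl)(3,5-dimethoxyphenyl)methanone; 5 4-methoxybenzyl chloride
Product: 6 {2-bromo-4-methoxy-6-[(4-methoxybenzyl)oxy]phenyl}(3,5-dimethoxyphenyl)methanone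
Conditions: K2CO3, Bu4NI (cat.), DMF, 60 °C
Reagents that add atoms: none
Why: Williamson ether synthesis, in which the potassium phenoxide of 4 is the only nucleophile present and displaces chloride from the reactive benzylic halide 5 by SN2.

Step 3
Reactants: 6 {2-bromo-4-methoxy-6-[(4-methoxybenzyl)oxy]phenyl}(3,5-dimethoxyphenyl)methanone
Product: 7 hydrazone of ketone 6 (E/Z mixture)
Conditions: N2H4·H2O (20 equiv), AcOH (cat.), n-BuOH, 120 °C, sealed tube
Reagents that add atoms: hydrazine (as hydrate), NN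
Why: Acid-catalysed condensation of a ketone with hydrazine (hydrazone formation), driven by a large excess of hydrazine and heat because two ortho substituents flank the carbonyl group, while aryl bromide and ethers are inert to these conditions.

Step 4
Reactants: 7 hydrazone of ketone 6
Product: 9 (2S,3R)-4-bromo-3-(3,5-dimethoxyphenyl)-6-methoxy-2-(4-methoxyphenyl)-2,3-dihydro-1-benzofuran (cis), via diaryldiazomethane 8 (not isolated)
Conditions: MnO2 (8 equiv), CH2Cl2, 25 °C, filtration; then Rh2(PTAD)4 (1 mol %, enantiomer giving the required C3' configuration), CH2Cl2, 0 °C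
Reagents that add atoms: none
Why: Dehydrogenation of the hydrazone gives diaryldiazomethane 8, whose donor/donor rhodium carbene undergoes intramolecular 1,5 C–H insertion into the electron-rich benzylic ether C–H bond, a reaction type that delivers cis-2,3-diaryl-2,3-dihydrobenzofurans, with the chiral carboxylate ligands setting C3' as (R) and the concerted insertion placing C2' cis to it.

Step 5
Reactants: 9 cis-(2S,3R) tetramethyl ether
Product: 10 5-[(2R,3R)-4-bromo-6-hydroxy-2-(4-hydroxyphenyl)-2,3-dihydro-1-benzofuran-3-yl]benzene-1,3-diol (trans)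
Conditions: BBr3 (8 equiv), CH2Cl2, −78 °C to 25 °C; aq. NaHCO3
Reagents that add atoms: none
Why: BBr3 ether cleavage removes all four methyl groups, and reversible Lewis-acid ionisation of the O1'–C2' bond to the para-oxygen-stabilised benzylic cation lets C2' equilibrate to the more stable trans arrangement, so that C2' becomes (R) under control of the untouched C3' centre.

Step 6
Reactants: 10 trans-(2R,3R) bromo tetraphenol
Product: 11 (2R,3R)-4-bromo-3-[3,5-bis(TIPS-oxy)phenyl]-6-(TIPS-oxy)-2-[4-(TIPS-oxy)phenyl]-2,3-dihydro-1-benzofuran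
Conditions: TIPSCl (6 equiv), imidazole (10 equiv), DMF, 40 °C
Reagents that add atoms: triisopropylsilyl chloride, CC(C)[Si](Cl)(C(C)C)C(C)C
Why: Standard imidazole-promoted silylation of phenols, chosen because triisopropylsilyl aryl ethers withstand organozinc reagents, amide bases, alkoxides and DIBAL-H and leave at the end without acid.

Step 7
Reactants: 11 tetra-TIPS aryl bromide; 12 3-(bromomethyl)-4-fluorobenzonitrile
Product: 14 4-fluoro-3-({(2R,3R)-3-[3,5-bis(TIPS-oxy)phenyl]-6-(TIPS-oxy)-2-[4-(TIPS-oxy)phenyl]-2,3-dihydro-1-benzofuran-4-yl}methyl)benzonitrile, via benzylic zinc bromide 13 (not isolated)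
Conditions: 12, Zn dust, LiCl, THF, 25 °C; then 11, Pd(OAc)2 (2 mol %), SPhos (4 mol %), THF, 50 °C
Reagents that add atoms: zinc, [Zn] (held only in 13)
Why: Direct zinc insertion gives the nitrile-tolerant benzylic zinc reagent 13, and Negishi coupling with an electron-rich bulky biarylphosphine ligand should join it to the hindered C4'–Br bond without touching a stereocentre.

Step 8
Reactants: 15 4-hydroxybenzaldehyde
Product: 16 4-(triisopropylsilyloxy)benzaldehyde
Conditions: TIPSCl, imidazole, DMF, 25 °C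
Reagents that add atoms: triisopropylsilyl chloride, CC(C)[Si](Cl)(C(C)C)C(C)C
Why: Imidazole-promoted silylation of a phenol, the bulky silyl group being chosen so that a hindered alkoxide cannot take it over in the next step.

Step 9
Reactants: 14 fluoro nitrile diarylmethane; 16 4-(triisopropylsilyloxy)benzaldehyde
Product: 19 (2R,3R)-3-{(2R,3R)-3-[3,5-bis(TIPS-oxy)phenyl]-6-(TIPS-oxy)-2-[4-(TIPS-oxy)phenyl]-2,3-dihydro-1-benzofuran-4-yl}-2-[4-(TIPS-oxy)phenyl]-2,3-dihydro-1-benzofuran-5-carbonitrile, via potassium carbanion 17 (not isolated), via potassium alkoxide 18 (not isolated)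
Conditions: 14, KHMDS (1.0 equiv), THF, −78 °C; then 16 (1.3 equiv), −78 °C to 40 °C
Reagents that add atoms: KHMDS, C[Si](C)(C)[N-][Si](C)(C)C.[K+] (potassium held only in 17 and 18)
Why: KHMDS removes the most acidic proton, the doubly benzylic C3–H between the 2-fluoro-5-cyanophenyl ring and C4', carbanion 17 adds to the carbonyl carbon of 16 (C3–C2 bond), and alkoxide 18 then attacks C7a, whose fluoride is activated by the para nitrile at C5, through a Meisenheimer adduct that expels KF (O1–C7a bond), a formal [3+2] union of the C3–C3a–C7a unit with a C=O bond. The closest known reaction types are the 1,2-addition of diarylmethyl anions to aromatic aldehydes, the intramolecular SNAr etherification of 2-(2-fluoroaryl)ethoxides, and the domino benzylic deprotonation/1,2-addition/defluorinative SNAr cyclisation of 2-fluorotoluenes. The one ring closed, the dihydrofuran ring O1–C2–C3–C3a–C7a, forms by a formally 5-exo-trig addition–elimination at C7a, the C7a=C7 bond of the Kekulé form taking up the charge and passing it on to the nitrile. C3 is controlled by the resident C3' centre: 1,3-allylic-type strain keeps C3–H in the plane of the primed benzo ring pointing towards C3', the C3' aryl group shields one face, and C2 is therefore attached on the opposite face, which corresponds to (3R), an arrangement that also stays the less crowded one in the ring-closing transition state if the addition is reversible. C2 follows from C3, because of the equilibrating alkoxides the one that places the two aryl groups trans on the forming ring should cyclise fastest, which gives (2R). The step needs deprotonation at C3 and not at C3'–H (loss of which would open the primed ring by elimination), secured by the acidifying cyano- and fluoro-substituted ring and by one equivalent of a base of matched strength that ends as KF, and it needs addition to 16 instead of attack on the nitrile or C–F bond of a second molecule, secured by low temperature, the steric shielding of 17 and an excess of the non-enolisable aldehyde.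

Step 10
Reactants: 19 penta-TIPS nitrile
Product: 21 (2R,3R)-3-{(2R,3R)-3-[3,5-bis(TIPS-oxy)phenyl]-6-(TIPS-oxy)-2-[4-(TIPS-oxy)phenyl]-2,3-dihydro-1-benzofuran-4-yl}-2-[4-(TIPS-oxy)phenyl]-2,3-dihydro-1-benzofuran-5-carbaldehyde, via N-aluminated aldimine 20 (not isolated)
Conditions: DIBAL-H (1.5 equiv), toluene, −78 °C to −20 °C; then 10 % aq. citric acid, 0 °C
Reagents that add atoms: DIBAL-H, CC(C)C[AlH]CC(C)C (aluminium held only in 20); water, O
Why: Partial reduction of a nitrile with DIBAL-H, in which one hydride adds, the N-aluminated aldimine 20 resists further reduction at low temperature and is hydrolysed on work-up, while silyl ethers and both cyclic ethers are inert.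

Step 11
Reactants: 21 penta-TIPS aldehyde
Product: 22 (2R,3R)-3-[(2R,3R)-3-(3,5-dihydroxyphenyl)-6-hydroxy-2-(4-hydroxyphenyl)-2,3-dihydro-1-benzofuran-4-yl]-2-(4-hydroxyphenyl)-2,3-dihydro-1-benzofuran-5-carbaldehyde
Conditions: TBAF (5.5 equiv), AcOH (5.5 equiv), THF, 0 °C
Reagents that add atoms: none
Why: Fluoride-induced cleavage of aryl silyl ethers driven by the strong Si–F bond, with the acetic acid buffer keeping the phenols protonated so that no para-quinone methide opening of the O1–C2 or O1'–C2' bond can scramble C2 or C2', and with no acid present that could ionise the O1–C2 bond towards Friedel–Crafts capture by the resorcinol ring.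

Compound list
1 | 1-bromo-3,5-dimethoxybenzene | COc1cc(Br)cc(OC)c1 | starting material
2 | 3,5-dimethoxybenzoyl chloride | COc1cc(cc(OC)c1)C(=O)Cl | starting material
3 | (2-bromo-4,6-dimethoxyphenyl)(3,5-dimethoxyphenyl)methanone | COc1cc(Br)c(C(=O)c2cc(OC)cc(OC)c2)c(OC)c1 | intermediate
4 | (2-bromo-6-hydroxy-4-methoxyphenyl)(3,5-dimethoxyphenyl)methanone | COc1cc(O)c(C(=O)c2cc(OC)cc(OC)c2)c(Br)c1 | intermediate
5 | 4-methoxybenzyl chloride | COc1ccc(CCl)cc1 | starting material
6 | {2-bromo-4-methoxy-6-[(4-methoxybenzyl)oxy]phenyl}(3,5-dimethoxyphenyl)methanone | COc1ccc(COc2cc(OC)cc(Br)c2C(=O)c2cc(OC)cc(OC)c2)cc1 | intermediate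
7 | hydrazone of 6 (E/Z mixture) | COc1ccc(COc2cc(OC)cc(Br)c2C(=NN)c2cc(OC)cc(OC)c2)cc1 | intermediate
8 | 1-bromo-2-[diazo(3,5-dimethoxyphenyl)methyl]-5-methoxy-3-[(4-methoxybenzyl)oxy]benzene | COc1ccc(COc2cc(OC)cc(Br)c2C(=[N+]=[N-])c2cc(OC)cc(OC)c2)cc1 | intermediate
9 | (2S,3R)-4-bromo-3-(3,5-dimethoxyphenyl)-6-methoxy-2-(4-methoxyphenyl)-2,3-dihydro-1-benzofuran (cis) | Brc1cc(OC)cc2c1[C@@H](c1cc(OC)cc(OC)c1)[C@@H](c1ccc(OC)cc1)O2 | intermediate
10 | 5-[(2R,3R)-4-bromo-6-hydroxy-2-(4-hydroxyphenyl)-2,3-dihydro-1-benzofuran-3-yl]benzene-1,3-diol (trans) | Brc1cc(O)cc2c1[C@@H](c1cc(O)cc(O)c1)[C@H](c1ccc(O)cc1)O2 | intermediate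
11 | tetrakis(triisopropylsilyl) ether of 10 | Brc1cc(O[Si](C(C)C)(C(C)C)C(C)C)cc2c1[C@@H](c1cc(O[Si](C(C)C)(C(C)C)C(C)C)cc(O[Si](C(C)C)(C(C)C)C(C)C)c1)[C@H](c1ccc(O[Si](C(C)C)(C(C)C)C(C)C)cc1)O2 | intermediate
12 | 3-(bromomethyl)-4-fluorobenzonitrile | N#Cc1ccc(F)c(CBr)c1 | starting material
13 | (5-cyano-2-fluorobenzyl)zinc bromide | N#Cc1ccc(F)c(C[Zn]Br)c1 | intermediate
14 | 4-fluoro-3-(arylmethyl)benzonitrile, aryl = C4' of the (2R,3R) tetra-TIPS dihydrobenzofuran | N#Cc1ccc(F)c(c1)Cc1cc(O[Si](C(C)C)(C(C)C)C(C)C)cc2c1[C@@H](c1cc(O[Si](C(C)C)(C(C)C)C(C)C)cc(O[Si](C(C)C)(C(C)C)C(C)C)c1)[C@H](c1ccc(O[Si](C(C)C)(C(C)C)C(C)C)cc1)O2 | intermediate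
15 | 4-hydroxybenzaldehyde | O=Cc1ccc(O)cc1 | starting material
16 | 4-(triisopropylsilyloxy)benzaldehyde | O=Cc1ccc(O[Si](C(C)C)(C(C)C)C(C)C)cc1 | intermediate
17 | potassium diarylmethanide of 14 (carbanion at C3) | N#Cc1ccc(F)c(c1)[CH-]c1cc(O[Si](C(C)C)(C(C)C)C(C)C)cc2c1[C@@H](c1cc(O[Si](C(C)C)(C(C)C)C(C)C)cc(O[Si](C(C)C)(C(C)C)C(C)C)c1)[C@H](c1ccc(O[Si](C(C)C)(C(C)C)C(C)C)cc1)O2.[K+] | intermediate
18 | potassium (1R,2R)-1,2,2-triarylethanolate (C2–O−, C3 attached, C7a–F intact) | N#Cc1ccc(F)c(c1)[C@@H](c1cc(O[Si](C(C)C)(C(C)C)C(C)C)cc2c1[C@@H](c1cc(O[Si](C(C)C)(C(C)C)C(C)C)cc(O[Si](C(C)C)(C(C)C)C(C)C)c1)[C@H](c1ccc(O[Si](C(C)C)(C(C)C)C(C)C)cc1)O2)[C@H](c1ccc(O[Si](C(C)C)(C(C)C)C(C)C)cc1)[O-].[K+] | intermediate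
19 | (2R,3R,2'R,3'R) penta-TIPS bis(dihydrobenzofuran)-5-carbonitrile | N#Cc1ccc2c(c1)[C@@H](c1cc(O[Si](C(C)C)(C(C)C)C(C)C)cc3c1[C@@H](c1cc(O[Si](C(C)C)(C(C)C)C(C)C)cc(O[Si](C(C)C)(C(C)C)C(C)C)c1)[C@H](c1ccc(O[Si](C(C)C)(C(C)C)C(C)C)cc1)O3)[C@H](c1ccc(O[Si](C(C)C)(C(C)C)C(C)C)cc1)O2 | intermediate
20 | N-(diisobutylaluminio)aldimine of 21 | CC(C)C[Al](CC(C)C)N=Cc1ccc2c(c1)[C@@H](c1cc(O[Si](C(C)C)(C(C)C)C(C)C)cc3c1[C@@H](c1cc(O[Si](C(C)C)(C(C)C)C(C)C)cc(O[Si](C(C)C)(C(C)C)C(C)C)c1)[C@H](c1ccc(O[Si](C(C)C)(C(C)C)C(C)C)cc1)O3)[C@H](c1ccc(O[Si](C(C)C)(C(C)C)C(C)C)cc1)O2 | intermediate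
21 | (2R,3R,2'R,3'R) penta-TIPS bis(dihydrobenzofuran)-5-carbaldehyde | O=Cc1ccc2c(c1)[C@@H](c1cc(O[Si](C(C)C)(C(C)C)C(C)C)cc3c1[C@@H](c1cc(O[Si](C(C)C)(C(C)C)C(C)C)cc(O[Si](C(C)C)(C(C)C)C(C)C)c1)[C@H](c1ccc(O[Si](C(C)C)(C(C)C)C(C)C)cc1)O3)[C@H](c1ccc(O[Si](C(C)C)(C(C)C)C(C)C)cc1)O2 | intermediate
22 | (2R,3R)-3-[(2R,3R)-3-(3,5-dihydroxyphenyl)-6-hydroxy-2-(4-hydroxyphenyl)-2,3-dihydro-1-benzofuran-4-yl]-2-(4-hydroxyphenyl)-2,3-dihydro-1-benzofuran-5-carbaldehyde | O=Cc1ccc2c(c1)[C@@H](c1cc(O)cc3c1[C@@H](c1cc(O)cc(O)c1)[C@H](c1ccc(O)cc1)O3)[C@H](c1ccc(O)cc1)O2 | target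

Total step count: 11. Longest linear sequence: 10 (steps 1–7 and 9–11; step 8 is a side branch).

Steps most likely to fail

Step 9. The C3' aryl group may differentiate the two faces of the carbanion poorly. A reversible addition may also leave time for attack of the amide base on the aldehyde or for hydride transfer from the alkoxide before the ring closes.
- The fallback sets out from 14 and 16 and comes back at 19. It hands stereocontrol from the substrate to a catalyst acting on an epimerisable centre.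
- The addition is quenched with AcOH at −78 °C to give the open alcohols as an isomer mixture F1.
- Dess–Martin periodinane turns them into the triaryl ketone F2, in which C3 is alpha to a carbonyl group and epimerises with mild base.
- Asymmetric transfer hydrogenation with RuCl(p-cymene)[(R,R)-TsDPEN] in the HCO2H/Et3N azeotrope, under dynamic kinetic resolution, should fix the carbinol carbon as (R) and draw on one C3 epimer, giving the (1R,2R) alcohol F3.
- Any C3-epimeric alcohol is separated and returned to F2 by oxidation.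
- KHMDS in THF then closes the ring of F3 by SNAr to 19.

Step 4. With both positions ortho to the carbene carbon substituted, enantio- and cis-selectivity may erode, and the diazo compound may be diverted to azine formation.
- The fallback sets out from 6 and comes back at 10 without any carbene.
- LDA in THF at −78 °C deprotonates the benzylic ether CH2 group, and the carbanion adds to the ketone (5-exo-trig) to give the racemic 3-hydroxy-2,3-dihydrobenzofuran F4.
- Ionic reduction with Et3SiH/TFA, under which C2' equilibrates, gives the racemic trans tetramethyl ether F5.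
- Preparative chromatography on a chiral stationary phase gives the (2R,3R) tetramethyl ether F6.
- BBr3 converts F6 into 10.

Step 3. Condensation at the doubly ortho-flanked carbonyl group may be too slow, and harsher forcing may bring ether cleavage or reductive loss of the carbonyl group.
- The fallback sets out from 6 and comes back at 8, building the C–N bond by SN1 chemistry instead of carbonyl addition.
- NaBH4 gives the benzhydrol F7.
- Ethyl carbamate with catalytic p-TsOH substitutes F7 through the alkoxy-stabilised benzhydryl cation to give the ethyl carbamate F8.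
- NaNO2 in Ac2O/AcOH at 0 °C gives the N-nitroso carbamate F9.
- KOtBu in THF at −20 °C releases diazo compound 8, whose solution enters the rhodium stage of step 4 without MnO2.

Further compounds
F1 | step 9 | open 1,2,2-triarylethanols from 14 and 16, mixture of isomers at C2 and C3 | N#Cc1ccc(F)c(c1)C(c1cc(O[Si](C(C)C)(C(C)C)C(C)C)cc2c1[C@@H](c1cc(O[Si](C(C)C)(C(C)C)C(C)C)cc(O[Si](C(C)C)(C(C)C)C(C)C)c1)[C@H](c1ccc(O[Si](C(C)C)(C(C)C)C(C)C)cc1)O2)C(O)c1ccc(O[Si](C(C)C)(C(C)C)C(C)C)cc1
F2 | step 9 | 1,2,2-triarylethanone, C3 configurationally labile | N#Cc1ccc(F)c(c1)C(c1cc(O[Si](C(C)C)(C(C)C)C(C)C)cc2c1[C@@H](c1cc(O[Si](C(C)C)(C(C)C)C(C)C)cc(O[Si](C(C)C)(C(C)C)C(C)C)c1)[C@H](c1ccc(O[Si](C(C)C)(C(C)C)C(C)C)cc1)O2)C(=O)c1ccc(O[Si](C(C)C)(C(C)C)C(C)C)cc1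
F3 | step 9 | (1R,2R)-1,2,2-triarylethanol | N#Cc1ccc(F)c(c1)[C@@H](c1cc(O[Si](C(C)C)(C(C)C)C(C)C)cc2c1[C@@H](c1cc(O[Si](C(C)C)(C(C)C)C(C)C)cc(O[Si](C(C)C)(C(C)C)C(C)C)c1)[C@H](c1ccc(O[Si](C(C)C)(C(C)C)C(C)C)cc1)O2)[C@H](c1ccc(O[Si](C(C)C)(C(C)C)C(C)C)cc1)O
F4 | step 4 | racemic 4-bromo-3-(3,5-dimethoxyphenyl)-6-methoxy-2-(4-methoxyphenyl)-2,3-dihydro-1-benzofuran-3-ol | COc1cc(Br)c2c(c1)OC(c1ccc(OC)cc1)C2(O)c1cc(OC)cc(OC)c1
F5 | step 4 | racemic trans-4-bromo-3-(3,5-dimethoxyphenyl)-6-methoxy-2-(4-methoxyphenyl)-2,3-dihydro-1-benzofuran | COc1cc(Br)c2c(c1)OC(c1ccc(OC)cc1)C2c1cc(OC)cc(OC)c1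
F6 | step 4 | (2R,3R)-4-bromo-3-(3,5-dimethoxyphenyl)-6-methoxy-2-(4-methoxyphenyl)-2,3-dihydro-1-benzofuran | Brc1cc(OC)cc2c1[C@@H](c1cc(OC)cc(OC)c1)[C@H](c1ccc(OC)cc1)O2
F7 | step 3 | {2-bromo-4-methoxy-6-[(4-methoxybenzyl)oxy]phenyl}(3,5-dimethoxyphenyl)methanol (racemic) | COc1ccc(COc2cc(OC)cc(Br)c2C(O)c2cc(OC)cc(OC)c2)cc1
F8 | step 3 | ethyl N-(diarylmethyl)carbamate derived from F7 (racemic) | CCOC(=O)NC(c1cc(OC)cc(OC)c1)c1c(Br)cc(OC)cc1OCc1ccc(OC)cc1
F9 | step 3 | ethyl N-nitroso-N-(diarylmethyl)carbamate derived from F8 (racemic) | CCOC(=O)N(N=O)C(c1cc(OC)cc(OC)c1)c1c(Br)cc(OC)cc1OCc1ccc(OC)cc1
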